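**Retrosynthetic overview**
1. Structural feature: the core is a bicyclo[3.2.1]oct-3-ene in which the six-membered ring C1′–C2′–C3′–C4′–C5′=C6′ is spanned by the two-carbon bridge C7–C8 (C7 on C3′, C8 on C1′), with oxygenated C4′ next to C3′. C7=C8 is therefore treated as an alkene standing on C3′ of a cyclohexa-1,3-diene (C1′=C6′–C5′=C4′) that adds across C1′/C4′; the extra C4′–C7 cyclopropane bond is cut afterwards because C4′ carries oxygen.
2. Target ⇐ aryl acetate methanolysis ⇐ diacetylation ⇐ Luche reduction at C4′ ⇐ hydrolysis of the C2′ ketal ⇐ fluoride opening (C4′–C7) of silyloxycyclopropane 26.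
3. 26 ⇐ intramolecular Diels–Alder reaction of (S)-diene 25, closing the cyclopentane C3′–C7–C8–C1′–C2′ and the cyclopropane C3′–C4′–C7 on the existing six-membered ring.
4. 25 ⇐ resolution of 24 ⇐ 1,2-addition of the geometrically defined alkenyllithium 22 (from syringaldehyde via a (Z)-enol triflate) to masked o-benzoquinone 13, then O-methylation.
5. 13 ⇐ PhI(OAc)2/MeOH dearomatisation of phenol 12 ⇐ 2,5-dimethoxyphenol by directed metalation–hydroxylation, O-allylation and para-Claisen rearrangement. Ring order: six-membered ring from the arene; cyclopentane and cyclopropane together (step 16); cyclopropane opened (step 17).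

Key step: step 16

Remark: C3′ is created by addition to a flat, achiral dienone, so 24 is made as a racemate and resolved; the route is written for the (S)-enantiomer 25, whose assignment is to be confirmed by X-ray analysis of a later crystalline intermediate.
Abbreviations and locants: TIPS = tri(propan-2-yl)silyl; Ar = 3,5-dimethoxy-4-(TIPS-oxy)phenyl; C7 = ArC, C8 = MeCH, C1′ = allyl carbon, C2′ = ketal/ketone carbon, C3′ = MeO-bearing quaternary carbon, C4′ = silyloxy/acetoxy carbon, C5′ = MeO alkene carbon, C6′ = alkene CH; exo = toward the C2′ bridge, endo = toward the C4′–C5′=C6′ bridge.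

**Fragment A: masked o-benzoquinone 13**

Step 1
Reactants: 1 2,5-dimethoxyphenol
Product: 2 1,4-dimethoxy-2-(methoxymethoxy)benzene
Conditions: NaH, MeOCH2Cl, THF–DMF, 0 °C → rt
Reagents that add atoms: chloromethyl methyl ether, COCCl
Why: Williamson-type O-alkylation of the sodium phenoxide gives the methoxymethyl ether, which protects the future C3′ oxygen and directs the metalation of step 2.

Step 2
Reactants: 2 1,4-dimethoxy-2-(methoxymethoxy)benzene
Product: 5 3,6-dimethoxy-2-(methoxymethoxy)phenol, via aryllithium 3 (not isolated), via dimethyl arylboronate 4 (not isolated)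
Conditions: n-BuLi, THF, 0 °C; B(OMe)3, −78 °C → rt; 30% aq. H2O2, 0 °C → rt
Reagents that add atoms: hydrogen peroxide, OO
Why: Directed ortho-metalation should occur at the only ring position flanked by two oxygen directors, and borylation followed by peroxide oxidation of the arylboronate (boron-to-oxygen 1,2-shift) installs the future C4′ oxygen.

Step 3
Reactants: 5 3,6-dimethoxy-2-(methoxymethoxy)phenol; 6 allyl bromide
Product: 7 2-(allyloxy)-1,4-dimethoxy-3-(methoxymethoxy)benzene
Conditions: K2CO3, DMF, 50 °C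
Reagents that add atoms: none
Why: Williamson ether synthesis on the phenoxide with a reactive allylic halide.

Step 4
Reactants: 7 2-(allyloxy)-1,4-dimethoxy-3-(methoxymethoxy)benzene
Product: 10 4-allyl-3,6-dimethoxy-2-(methoxymethoxy)phenol, via ortho-dienone 8 (not isolated), via para-dienone 9 (not isolated)
Conditions: PhNEt2, 195 °C, sealed tube
Reagents that add atoms: none
Why: Aromatic para-Claisen rearrangement: with both ortho positions blocked, the [3,3] shift to an ortho carbon is followed by a Cope shift to the para carbon and tautomerisation, which places the allyl group para to the regenerated phenol (future C1′ and C4′–O), as is known for allyl 2,6-dimethoxyphenyl ether.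

Step 5
Reactants: 10 4-allyl-3,6-dimethoxy-2-(methoxymethoxy)phenol
Product: 11 [4-allyl-3,6-dimethoxy-2-(methoxymethoxy)phenoxy]tri(propan-2-yl)silane
Conditions: NaH, i-Pr3SiCl, THF, 0 °C → rt
Reagents that add atoms: chlorotri(propan-2-yl)silane, CC(C)[Si](Cl)(C(C)C)C(C)C
Why: O-Silylation of the sodium phenoxide; the bulky TIPS group is chosen because it has to survive the dearomatisation of step 7 and must not migrate to the neighbouring alkoxide in step 14.

Step 6
Reactants: 11 [4-allyl-3,6-dimethoxy-2-(methoxymethoxy)phenoxy]tri(propan-2-yl)silane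
Product: 12 3-allyl-2,5-dimethoxy-6-(TIPS-oxy)phenol
Conditions: conc. HCl (cat.), MeOH, 40 °C
Reagents that add atoms: none
Why: Acid-catalysed transacetalisation removes the methoxymethyl ether, whereas aryl TIPS ethers are stable to dilute methanolic HCl.

Step 7
Reactants: 12 3-allyl-2,5-dimethoxy-6-(TIPS-oxy)phenol
Product: 13 5-allyl-3,6,6-trimethoxy-2-(TIPS-oxy)cyclohexa-2,4-dien-1-one
Conditions: PhI(OAc)2, MeOH, 0 °C; used without storage
Reagents that add atoms: methanol, CO
Why: Oxidative dearomatisation of a 2-methoxyphenol with a hypervalent iodine reagent in methanol (masked o-benzoquinone formation); methanol should attack the methoxy-bearing ortho carbon because the silyloxy-bearing one is shielded by the TIPS group, and the fully substituted dienone should dimerise only slowly.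

**Fragment B: (Z)-alkenyl iodide 21**

Step 8
Reactants: 14 syringaldehyde
Product: 15 3,5-dimethoxy-4-(TIPS-oxy)benzaldehyde
Conditions: NaH, i-Pr3SiCl, THF, 0 °C → rt
Reagents that add atoms: chlorotri(propan-2-yl)silane, CC(C)[Si](Cl)(C(C)C)C(C)C
Why: O-Silylation of the phenoxide gives a protecting group that tolerates the organometallic steps and is later removed by fluoride together with the C4′ silyl group.

Step 9
Reactants: 15 3,5-dimethoxy-4-(TIPS-oxy)benzaldehyde
Product: 16 1-[3,5-dimethoxy-4-(TIPS-oxy)phenyl]propan-1-ol (racemic)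
Conditions: EtMgBr, THF, 0 °C; aq. NH4Cl
Reagents that add atoms: ethylmagnesium bromide, CC[Mg]Br
Why: Grignard addition to an aromatic aldehyde; the carbinol centre is removed in the next step.

Step 10
Reactants: 16 1-[3,5-dimethoxy-4-(TIPS-oxy)phenyl]propan-1-ol
Product: 17 1-[3,5-dimethoxy-4-(TIPS-oxy)phenyl]propan-1-one
Conditions: MnO2, CH2Cl2, rt
Reagents that add atoms: none
Why: Selective oxidation of an electron-rich benzylic alcohol with activated MnO2.

Step 11
Reactants: 17 1-[3,5-dimethoxy-4-(TIPS-oxy)phenyl]propan-1-one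
Product: 19 (Z)-1-[3,5-dimethoxy-4-(TIPS-oxy)phenyl]prop-1-en-1-yl trifluoromethanesulfonate, via potassium enolate 18 (not isolated)
Conditions: KN(SiMe3)2, THF, −78 °C; PhNTf2, −78 → 0 °C
Reagents that add atoms: N-phenylbis(trifluoromethanesulfonimide), O=S(=O)(N(c1ccccc1)S(=O)(=O)C(F)(F)F)C(F)(F)F
Why: Kinetic deprotonation of an aryl ethyl ketone gives the (Z)-enolate (oxygen cis to methyl, allylic strain between aryl and methyl avoided), and O-triflation fixes this geometry, which later becomes the exo methyl group at C8.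

Step 12
Reactants: 19 (Z)-enol triflate
Product: 20 trimethyl{(Z)-1-[3,5-dimethoxy-4-(TIPS-oxy)phenyl]prop-1-en-1-yl}stannane
Conditions: Me3SnSnMe3, Pd(PPh3)4 (cat.), LiCl, THF, 65 °C
Reagents that add atoms: hexamethylditin, C[Sn](C)(C)[Sn](C)(C)C
Why: Pd-catalysed stannylation of an enol triflate (oxidative addition, transmetalation with the distannane, reductive elimination) proceeds with retention of alkene geometry.

Step 13
Reactants: 20 (Z)-alkenylstannane
Product: 21 {4-[(Z)-1-iodoprop-1-en-1-yl]-2,6-dimethoxyphenoxy}tri(propan-2-yl)silane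
Conditions: I2, CH2Cl2, 0 °C
Reagents that add atoms: iodine, II
Why: Iododestannylation at the alkenyl carbon occurs with retention and gives a halide that undergoes lithium exchange in ether, where the α-arylalkenyllithium should be configurationally stable.

**Coupling, resolution, key step and endgame**

Step 14
Reactants: 21 (Z)-alkenyl iodide; 13 5-allyl-3,6,6-trimethoxy-2-(TIPS-oxy)cyclohexa-2,4-dien-1-one
Product: 24 racemic 4-allyl-6-[(Z)-1-Ar-prop-1-en-1-yl]-2,5,5,6-tetramethoxy-1-(TIPS-oxy)cyclohexa-1,3-diene, via alkenyllithium 22 (not isolated), via lithium alkoxide 23 (not isolated)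
Conditions: t-BuLi (2 equiv), Et2O, −78 °C; 13 in Et2O, −78 → −40 °C; MeOSO2CF3, −78 → 0 °C; chromatography on Et3N-deactivated silica
Reagents that add atoms: methyl trifluoromethanesulfonate, COS(=O)(=O)C(F)(F)F
Why: Iodine–lithium exchange with retention, 1,2-addition of the hard organolithium to the dienone carbonyl (as known for quinone monoketals) and O-methylation of the lithium alkoxide at low temperature, before the TIPS group can shift to it, give the tertiary methyl ether; the carbonyl is flat and achiral, so C3′ forms as a racemate.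

Step 15
Reactants: 24 racemic diene
Product: 25 (6S)-4-allyl-6-[(Z)-1-Ar-prop-1-en-1-yl]-2,5,5,6-tetramethoxy-1-(TIPS-oxy)cyclohexa-1,3-diene (C3′ = S)
Conditions: preparative HPLC on amylose tris(3,5-dimethylphenylcarbamate), hexane–i-PrOH with 0.1% Et3N
Reagents that add atoms: none
Why: Chromatographic resolution of the enantiomers of a neutral, lipophilic compound on a polysaccharide chiral phase supplies the single stereocentre needed before the cycloaddition.

Step 16
Reactants: 25 (S)-diene
Product: 26 5-allyl-7-Ar-1,3,8,8-tetramethoxy-6-exo-methyl-2-(TIPS-oxy)tricyclo[3.2.1.0(2,7)]oct-3-ene (C1 = C3′; C2 = C4′; C3 = C5′; C4 = C6′; C5 = C1′; C6 = C8; C7 = C7; C8 = C2′)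
Conditions: PhMe (0.01 M), 2,6-lutidine (0.2 equiv), 2,6-di-tert-butyl-4-methylphenol (cat.), 160 °C, sealed base-washed tube
Reagents that add atoms: none
Why: Heating brings the C3′-bound alkene over the silyloxydiene, and a concerted, suprafacial thermal [4+2] cycloaddition forms C8–C1′ and C7–C4′ in one step; the closest known reaction type is the intramolecular Diels–Alder reaction of 5-vinylcyclohexa-1,3-dienes and 6-alkenylcyclohexa-2,4-dienones to tricyclo[3.2.1.0(2,7)]oct-3-enes. The cyclopentane (C3′–C7–C8–C1′–C2′) closes by bonding of the outer alkene carbon C8 to the distal diene terminus C1′ and the cyclopropane (C3′–C4′–C7) by bonding of C7 to the adjacent terminus C4′, the only bridged mode that a tether of zero atoms allows. C1′ and C4′ are set by the diene face on which the alkenyl group stands, that is by the (S) centre C3′, and the quaternary C7 follows from the same constraint. C8 is set by the (Z) alkene geometry, since the methyl group cis to C3′ ends exo. Beyond this the step needs only periselectivity over a [3,3] shift of the vinylcyclohexadiene and over acid-triggered loss of the tertiary allylic methoxy group, which the quaternary C2′ and C3′ (no 1,5-hydrogen shift possible), base-washed glass and the hindered base should secure.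

Step 17
Reactants: 26 tricyclic silyloxycyclopropane
Product: 28 5-allyl-7-endo-(4-hydroxy-3,5-dimethoxyphenyl)-1,3,8,8-tetramethoxy-6-exo-methylbicyclo[3.2.1]oct-3-en-2-one, via cyclopropanol 27 (not isolated)
Conditions: Bu4NF (4 equiv), wet THF, 0 → 50 °C; aq. NH4Cl
Reagents that add atoms: none
Why: Fluoride cleaves both silyl ethers and the cyclopropanolate opens by homoenolate-type C4′–C7 cleavage toward the benzylic carbon (base-induced cyclopropanol ring opening), with protonation at C7 on the exo face opposite the breaking bond (inversion), so the aryl group turns endo; the C2′–OMe bonds are not aligned for a fragmentation toward C3′.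

Step 18
Reactants: 28 enone ketal
Product: 29 5-allyl-7-endo-(4-hydroxy-3,5-dimethoxyphenyl)-1,3-dimethoxy-6-exo-methylbicyclo[3.2.1]oct-3-ene-2,8-dione
Conditions: 2 M aq. HCl, THF, 50 °C
Reagents that add atoms: water, O
Why: Acid-catalysed ketal hydrolysis frees the C2′ ketone while the C4′ carbonyl is still present, because the α-methoxy enone resists hydrolysis (protonation at C6′ would place an oxocarbenium ion next to the carbonyl), whereas a simple enol ether at C5′ would not survive.

Step 19
Reactants: 29 enedione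
Product: 30 5-allyl-2-hydroxy-7-endo-(4-hydroxy-3,5-dimethoxyphenyl)-1,3-dimethoxy-6-exo-methylbicyclo[3.2.1]oct-3-en-8-one (2-OH on the face turned to the C6–C7 bridge)
Conditions: NaBH4, CeCl3·7H2O, MeOH, −78 → −40 °C; aq. NaHCO3
Reagents that add atoms: none
Why: Luche reduction should reduce the conjugated C4′ ketone by 1,2-addition in preference to the non-conjugated C2′ ketone, which lies between two quaternary carbons, and hydride should enter from the face under the C2′ carbonyl bridge, away from the endo aryl group on C7, which sets C4′ with its hydroxyl toward the C7–C8 bridge.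

Step 20
Reactants: 30 hydroxy ketone
Product: 31 diacetate of 30 (aryl acetate and C4′ acetate)
Conditions: Ac2O, pyridine, 4-(dimethylamino)pyridine (cat.), CH2Cl2, 0 °C → rt
Reagents that add atoms: acetic anhydride, CC(=O)OC(C)=O
Why: Nucleophile-catalysed acylation esterifies the hindered secondary alcohol and, unavoidably, the phenol.

Step 21
Reactants: 31 diacetate
Product: 32 CNP0373655.1 (7R,8S,1′S,3′S,4′R in the neolignan locants)
Conditions: K2CO3 (0.2 equiv), MeOH, 0 °C
Reagents that add atoms: none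
Why: Base-catalysed transesterification cleaves the aryl acetate (phenoxide leaving group) far faster than the hindered secondary alkyl acetate, and no stereocentre is epimerisable under these conditions.

**Compound list**
1 | 2,5-dimethoxyphenol | COc1ccc(OC)c(O)c1 | starting material
2 | 1,4-dimethoxy-2-(methoxymethoxy)benzene | COCOc1cc(OC)ccc1OC | intermediate
3 | [3,6-dimethoxy-2-(methoxymethoxy)phenyl]lithium (formed in situ) | COCOc1c([Li])c(OC)ccc1OC | intermediate
4 | dimethyl [3,6-dimethoxy-2-(methoxymethoxy)phenyl]boronate (formed in situ) | COCOc1c(B(OC)OC)c(OC)ccc1OC | intermediate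
5 | 3,6-dimethoxy-2-(methoxymethoxy)phenol | COCOc1c(O)c(OC)ccc1OC | intermediate
6 | allyl bromide (3-bromoprop-1-ene) | C=CCBr | starting material
7 | 2-(allyloxy)-1,4-dimethoxy-3-(methoxymethoxy)benzene | C=CCOc1c(OCOC)c(OC)ccc1OC | intermediate
8 | 6-allyl-3,6-dimethoxy-2-(methoxymethoxy)cyclohexa-2,4-dien-1-one (racemic, formed in situ) | C=CCC1(OC)C=CC(OC)=C(OCOC)C1=O | intermediate
9 | 4-allyl-3,6-dimethoxy-2-(methoxymethoxy)cyclohexa-2,5-dien-1-one (racemic, formed in situ) | C=CCC1C=C(OC)C(=O)C(OCOC)=C1OC | intermediate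
10 | 4-allyl-3,6-dimethoxy-2-(methoxymethoxy)phenol | C=CCc1cc(OC)c(O)c(OCOC)c1OC | intermediate
11 | [4-allyl-3,6-dimethoxy-2-(methoxymethoxy)phenoxy]tri(propan-2-yl)silane | C=CCc1cc(OC)c(O[Si](C(C)C)(C(C)C)C(C)C)c(OCOC)c1OC | intermediate
12 | 3-allyl-2,5-dimethoxy-6-[tri(propan-2-yl)silyloxy]phenol | C=CCc1cc(OC)c(O[Si](C(C)C)(C(C)C)C(C)C)c(O)c1OC | intermediate
13 | 5-allyl-3,6,6-trimethoxy-2-[tri(propan-2-yl)silyloxy]cyclohexa-2,4-dien-1-one | C=CCC1=CC(OC)=C(O[Si](C(C)C)(C(C)C)C(C)C)C(=O)C1(OC)OC | intermediate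
14 | syringaldehyde (4-hydroxy-3,5-dimethoxybenzaldehyde) | COc1cc(C=O)cc(OC)c1O | starting material
15 | 3,5-dimethoxy-4-[tri(propan-2-yl)silyloxy]benzaldehyde | COc1cc(C=O)cc(OC)c1O[Si](C(C)C)(C(C)C)C(C)C | intermediate
16 | 1-{3,5-dimethoxy-4-[tri(propan-2-yl)silyloxy]phenyl}propan-1-ol (racemic) | CCC(O)c1cc(OC)c(O[Si](C(C)C)(C(C)C)C(C)C)c(OC)c1 | intermediate
17 | 1-{3,5-dimethoxy-4-[tri(propan-2-yl)silyloxy]phenyl}propan-1-one | CCC(=O)c1cc(OC)c(O[Si](C(C)C)(C(C)C)C(C)C)c(OC)c1 | intermediate
18 | potassium (Z)-1-{3,5-dimethoxy-4-[tri(propan-2-yl)silyloxy]phenyl}prop-1-en-1-olate (formed in situ) | C/C=C(\[O-])c1cc(OC)c(O[Si](C(C)C)(C(C)C)C(C)C)c(OC)c1.[K+] | intermediate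
19 | (Z)-1-{3,5-dimethoxy-4-[tri(propan-2-yl)silyloxy]phenyl}prop-1-en-1-yl trifluoromethanesulfonate | C/C=C(\OS(=O)(=O)C(F)(F)F)c1cc(OC)c(O[Si](C(C)C)(C(C)C)C(C)C)c(OC)c1 | intermediate
20 | trimethyl[(Z)-1-{3,5-dimethoxy-4-[tri(propan-2-yl)silyloxy]phenyl}prop-1-en-1-yl]stannane | C/C=C(\[Sn](C)(C)C)c1cc(OC)c(O[Si](C(C)C)(C(C)C)C(C)C)c(OC)c1 | intermediate
21 | {4-[(Z)-1-iodoprop-1-en-1-yl]-2,6-dimethoxyphenoxy}tri(propan-2-yl)silane | C/C=C(\I)c1cc(OC)c(O[Si](C(C)C)(C(C)C)C(C)C)c(OC)c1 | intermediate
22 | [(E)-1-{3,5-dimethoxy-4-[tri(propan-2-yl)silyloxy]phenyl}prop-1-en-1-yl]lithium, lithium cis to methyl (formed in situ) | C/C=C(\[Li])c1cc(OC)c(O[Si](C(C)C)(C(C)C)C(C)C)c(OC)c1 | intermediate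
23 | lithium 5-allyl-1-[(Z)-1-Ar-prop-1-en-1-yl]-3,6,6-trimethoxy-2-[tri(propan-2-yl)silyloxy]cyclohexa-2,4-dien-1-olate (racemic, formed in situ) | C=CCC1=CC(OC)=C(O[Si](C(C)C)(C(C)C)C(C)C)C([O-])(/C(=C\C)c2cc(OC)c(O[Si](C(C)C)(C(C)C)C(C)C)c(OC)c2)C1(OC)OC.[Li+] | intermediate
24 | racemic 4-allyl-6-[(Z)-1-Ar-prop-1-en-1-yl]-2,5,5,6-tetramethoxy-1-[tri(propan-2-yl)silyloxy]cyclohexa-1,3-diene (diene C1′(allyl)=C6′H–C5′(OMe)=C4′(OTIPS); C3′(OMe)(alkenyl); C2′(OMe)2) | C=CCC1=CC(OC)=C(O[Si](C(C)C)(C(C)C)C(C)C)C(OC)(/C(=C\C)c2cc(OC)c(O[Si](C(C)C)(C(C)C)C(C)C)c(OC)c2)C1(OC)OC | intermediate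
25 | (6S)-4-allyl-6-[(Z)-1-Ar-prop-1-en-1-yl]-2,5,5,6-tetramethoxy-1-[tri(propan-2-yl)silyloxy]cyclohexa-1,3-diene (C3′ = S) | C=CCC1=CC(OC)=C(O[Si](C(C)C)(C(C)C)C(C)C)[C@@](OC)(/C(=C\C)c2cc(OC)c(O[Si](C(C)C)(C(C)C)C(C)C)c(OC)c2)C1(OC)OC | intermediate
26 | 5-allyl-7-Ar-1,3,8,8-tetramethoxy-6-methyl-2-[tri(propan-2-yl)silyloxy]tricyclo[3.2.1.0(2,7)]oct-3-ene; methyl exo, aryl on the cyclopropane carbon C7 exo | C=CC[C@]12C=C(OC)[C@]3(O[Si](C(C)C)(C(C)C)C(C)C)[C@](OC)(C1(OC)OC)[C@]3(c4cc(OC)c(O[Si](C(C)C)(C(C)C)C(C)C)c(OC)c4)[C@@H]2C | intermediate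
27 | 5-allyl-7-(4-hydroxy-3,5-dimethoxyphenyl)-1,3,8,8-tetramethoxy-6-methyltricyclo[3.2.1.0(2,7)]oct-3-en-2-ol (formed in situ as its alkoxide) | C=CC[C@]12C=C(OC)[C@]3(O)[C@](OC)(C1(OC)OC)[C@]3(c4cc(OC)c(O)c(OC)c4)[C@@H]2C | intermediate
28 | 5-allyl-7-(4-hydroxy-3,5-dimethoxyphenyl)-1,3,8,8-tetramethoxy-6-methylbicyclo[3.2.1]oct-3-en-2-one; aryl endo, methyl exo | C=CC[C@]12C=C(OC)C(=O)[C@](OC)(C1(OC)OC)[C@@H](c3cc(OC)c(O)c(OC)c3)[C@@H]2C | intermediate
29 | 5-allyl-7-(4-hydroxy-3,5-dimethoxyphenyl)-1,3-dimethoxy-6-methylbicyclo[3.2.1]oct-3-ene-2,8-dione; aryl endo, methyl exo | C=CC[C@]12C=C(OC)C(=O)[C@](OC)(C1=O)[C@@H](c3cc(OC)c(O)c(OC)c3)[C@@H]2C | intermediate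
30 | 5-allyl-2-hydroxy-7-(4-hydroxy-3,5-dimethoxyphenyl)-1,3-dimethoxy-6-methylbicyclo[3.2.1]oct-3-en-8-one; aryl endo, methyl exo, 2-OH toward the C6–C7 bridge | C=CC[C@]12C=C(OC)[C@@H](O)[C@](OC)(C1=O)[C@@H](c3cc(OC)c(O)c(OC)c3)[C@@H]2C | intermediate
31 | 4-(2-acetoxy-5-allyl-1,3-dimethoxy-6-methyl-8-oxobicyclo[3.2.1]oct-3-en-7-yl)-2,6-dimethoxyphenyl acetate; configuration as in 30 | C=CC[C@]12C=C(OC)[C@@H](OC(C)=O)[C@](OC)(C1=O)[C@@H](c3cc(OC)c(OC(C)=O)c(OC)c3)[C@@H]2C | intermediate
32 | CNP0373655.1: 5-allyl-7-(4-hydroxy-3,5-dimethoxyphenyl)-1,3-dimethoxy-6-methyl-8-oxobicyclo[3.2.1]oct-3-en-2-yl acetate, (7R,8S,1′S,3′S,4′R) in the neolignan locants | C=CC[C@]12C=C(OC)[C@@H](OC(C)=O)[C@](OC)(C1=O)[C@@H](c1cc(OC)c(O)c(OC)c1)[C@@H]2C | target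

**Step count and risks**
Total step count: 21. Longest linear sequence: 15 steps (steps 1–7, then 14–21).

Steps most likely to fail:

Step 16. The cycloaddition may stall or revert, because it joins an electron-rich diene to an electron-rich styrene and builds a fully substituted cyclopropane, or the diene may ionise or undergo a [3,3] shift at the temperature required. Fallback: the same two bonds would be formed by a cation-radical Diels–Alder reaction, a different, stepwise mechanism known for electron-rich styrenes and dienes. One-electron oxidation of 25 with (4-BrC6H4)3N SbCl6 (cat.) and 2,6-di-tert-butylpyridine in CH2Cl2 at 0 °C (or with Ru(bpz)3(PF6)2 under visible light) should trigger bonding of C8 to C1′ and then of C7 to C4′ at low temperature. The fallback sets out from 25, returns to the route at 26 and makes no new compound (F0).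

Step 18. The bridging C2′ ketal lies between two quaternary carbons and is deactivated by the C3′ methoxy group, so the acid strength it needs may also hydrolyse the C5′ enol ether. Fallback: both hydrolyses are driven to completion. Treatment of 28 with 6 M aq. HCl in dioxane at 70 °C would give 5-allyl-3-hydroxy-7-(4-hydroxy-3,5-dimethoxyphenyl)-1-methoxy-6-methylbicyclo[3.2.1]oct-3-ene-2,8-dione F1, a diosphenol whose only possible enol is C5′(OH)=C6′ because C3′ is quaternary. O-Methylation of this enol with Me3SiCHN2 in MeOH–PhMe, which should be faster than methylation of the doubly ortho-substituted phenol, restores the C5′ methyl enol ether. The fallback sets out from 28 and returns at 29.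

Step 19. Hydride may attack the strained C2′ carbonyl in competition with the conjugated C4′ carbonyl. Fallback: both carbonyls of 29 are reduced with excess NaBH4/CeCl3·7H2O in MeOH to 5-allyl-7-(4-hydroxy-3,5-dimethoxyphenyl)-1,3-dimethoxy-6-methylbicyclo[3.2.1]oct-3-ene-2,8-diol F2, in which the configuration of the C2′ carbinol is immaterial. Acetylation with Ac2O in pyridine at 0 °C without an acyl-transfer catalyst should esterify the phenol and the C4′ hydroxyl but leave the C2′ hydroxyl, which sits between two quaternary bridgeheads, giving 4-(2-acetoxy-5-allyl-8-hydroxy-1,3-dimethoxy-6-methylbicyclo[3.2.1]oct-3-en-7-yl)-2,6-dimethoxyphenyl acetate F3. Oxidation of the remaining carbinol with Dess–Martin periodinane buffered with NaHCO3 regenerates the C2′ ketone. The fallback sets out from 29 and returns at 31.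

Further compounds
F0 | step 16 | none | none
F1 | step 18 | 5-allyl-3-hydroxy-7-(4-hydroxy-3,5-dimethoxyphenyl)-1-methoxy-6-methylbicyclo[3.2.1]oct-3-ene-2,8-dione | C=CC[C@]12C=C(O)C(=O)[C@](OC)(C1=O)[C@@H](c3cc(OC)c(O)c(OC)c3)[C@@H]2C
F2 | step 19 | 5-allyl-7-(4-hydroxy-3,5-dimethoxyphenyl)-1,3-dimethoxy-6-methylbicyclo[3.2.1]oct-3-ene-2,8-diol (C8 carbinol configuration undefined) | C=CC[C@]12C=C(OC)[C@@H](O)[C@](OC)(C1O)[C@@H](c3cc(OC)c(O)c(OC)c3)[C@@H]2C
F3 | step 19 | 4-(2-acetoxy-5-allyl-8-hydroxy-1,3-dimethoxy-6-methylbicyclo[3.2.1]oct-3-en-7-yl)-2,6-dimethoxyphenyl acetate (C8 carbinol configuration undefined) | C=CC[C@]12C=C(OC)[C@@H](OC(C)=O)[C@](OC)(C1O)[C@@H](c3cc(OC)c(OC(C)=O)c(OC)c3)[C@@H]2C
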